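A direct plan would take 2,4,6-trihydroxybenzaldehyde A1 through benzylation, iodination, MOM protection, Dakin oxidation, SNAr on 4-fluorobenzaldehyde A2 and MOM removal to iodophenol A3.
It would close the first pyranone by palladium-catalysed carbonylative annulation of A3 with 4-ethynylanisole A4 to flavone aldehyde A5.
It would build the second flavone by Claisen–Schmidt condensation with 1-(2,6-dihydroxy-4-methoxyphenyl)ethanone A6 and oxidative cyclisation to dibenzyl ether A7, and finish by debenzylation.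
Weak point 1, the six-operation run to A3: protecting-group and redox changes that build a single C–O bond and depend on an unsecured ortho-iodination.
Weak point 2, the carbonylative annulation: a di-ortho-substituted, electron-rich aryl iodide with a free aldehyde in hot amine invites direct alkynylation, aurone closure and aldehyde condensation at the one step that makes a ring of the core.
Weak point 3, the endgame: condensation with an unprotected dihydroxyacetophenone is sluggish, and the last step exposes two aryl methyl ethers and a 5,7,8-trioxygenated flavone (prone to ring-opening isomerisation) to a boron Lewis acid.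

**Retrosynthetic overview**
Ring A of flavone unit 1 (C4a, C5, C6, C7, C8, C8a, carrying 5-OH, 7-OH and the C8–O–aryl ether) would be made last. It is cut at C5–C6 and C7–C8, back to a monocyclic 4-pyranone ester 7 that holds C8 as an aryloxymethyl group, plus an acetyl donor for C6–C7.
The O–C8 bond is therefore made as an alkyl aryl ether (Williamson alkylation of the 4'-OH of genkwanin, which is unit 2 complete) and becomes the diaryl ether when ring A aromatises: no aryl halide, no SNAr, no metal coupling.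
Ring C of unit 1 closes before ring A, by C-acylation of the β-keto ester with an arylpropynoyl chloride and 6-endo oxa-Michael addition; this fixes O1–C8a and hence the 8-aryloxy (not 6-aryloxy) pattern.
Ring order: unit 2 (bought), ring C of unit 1, ring A of unit 1; no protecting group, no redox step and no deprotection at the end.

Key step: step 4

Assumption: genkwanin (3) is used as purchased, and its chelated 5-OH is carried unprotected (it costs one equivalent of base in step 4). Atom labels C4a to C8a and O1 refer to flavone unit 1 of the target, the unit with the 4-methoxyphenyl group.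

Step 1
Reactants: 1 3-(4-methoxyphenyl)prop-2-ynoic acid
Product: 2 3-(4-methoxyphenyl)prop-2-ynoyl chloride
Conditions: (COCl)2 (1.3 equiv), DMF (cat.), CH2Cl2, 0 °C to rt; evaporated and used crude
Reagents that add atoms: oxalyl chloride, O=C(Cl)C(=O)Cl
Why: Acyl chloride formation through the chloroiminium (Vilsmeier-type) catalyst is standard for arylpropiolic acids, and low temperature with immediate use should keep HCl from adding to the triple bond.

Step 2
Reactants: 3 genkwanin (5-hydroxy-2-(4-hydroxyphenyl)-7-methoxy-4H-chromen-4-one); 4 ethyl 4-chloro-3-oxobutanoate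
Product: 5 ethyl 4-[4-(5-hydroxy-7-methoxy-4-oxo-4H-chromen-2-yl)phenoxy]-3-oxobutanoate
Conditions: NaH (2.1 equiv), THF–DMF, 0 °C; 4 (1.05 equiv), 0 to 45 °C; 1 M HCl
Reagents that add atoms: none
Why: Williamson ether synthesis, in which the 4'-phenoxide (the most acidic and least hindered OH) displaces chloride from the sodium enolate of 4 by SN2, while the chelated 5-OH is a poor nucleophile and should stay unalkylated with one equivalent of electrophile.

Step 3
Reactants: 5 ethyl 4-[4-(5-hydroxy-7-methoxy-4-oxo-4H-chromen-2-yl)phenoxy]-3-oxobutanoate; 2 3-(4-methoxyphenyl)prop-2-ynoyl chloride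
Product: 7 ethyl 2-{[4-(5-hydroxy-7-methoxy-4-oxo-4H-chromen-2-yl)phenoxy]methyl}-6-(4-methoxyphenyl)-4-oxo-4H-pyran-3-carboxylate, via ynone tricarbonyl 6 (not isolated)
Conditions: MgCl2 (2.2 equiv), pyridine (4 equiv), CH2Cl2–MeCN, 0 °C; 2 (1.1 equiv), 0 °C to rt; 1 M HCl wash; then DMAP (20 mol%), DMF, 40 °C
Reagents that add atoms: none
Why: Soft-enolisation C-acylation of the magnesium chelate of the β-keto ester gives 6, whose only ketone enol oxygen then adds to the ynone in a 6-endo-dig oxa-Michael addition (amine catalysis through addition–elimination at the β-carbon), so the 4-pyranone forms as a single regioisomer with the pyranone C2 (future C8a) bonded to the aryloxymethyl carbon (future C8) and C3 (future C4a) bearing the ester (future C5).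

Step 4
Reactants: 7 ethyl 2-{[4-(5-hydroxy-7-methoxy-4-oxo-4H-chromen-2-yl)phenoxy]methyl}-6-(4-methoxyphenyl)-4-oxo-4H-pyran-3-carboxylate; 8 1-acetylimidazole
Product: 10 5,7-dihydroxy-8-[4-(5-hydroxy-7-methoxy-4-oxo-4H-chromen-2-yl)phenoxy]-2-(4-methoxyphenyl)-4H-chromen-4-one, via C8-acetyl pyranone 9 (not isolated)
Conditions: LiN(SiMe3)2 (2.1 equiv), THF, −78 °C; 8 (1.1 equiv), −78 to −20 °C; LiN(iPr)2 (3.0 equiv), −78 to 0 °C; 1 M HCl to pH 3, 0 °C
Reagents that add atoms: none
Why: LiN(SiMe3)2 removes the 5-OH proton of unit 2 and a C8–H of the aryloxymethyl group (vinylogous to the C4 ketone and to the ester), the extended enolate is C-acetylated at C8 by 8 (bond C7–C8) and the more acidic 9 stays as its C8 enolate, then LiN(iPr)2 forms the terminal methyl carbanion of that enolate (a dianion of the β-diketone type), which attacks the ester carbon in an intramolecular Claisen (Dieckmann-type) condensation (bond C5–C6), and loss of ethoxide with enolisation of the cyclic 1,3-dione gives the 5,7-dihydroxy benzene ring. The closest known reaction type is the acylation–Claisen benzannulation of laterally metalated ortho-toluate esters and 2-methyl-4-pyranones to 1,3-dihydroxyarenes, and, in biosynthesis, the Claisen folding of a poly-β-carbonyl chain to an acylphloroglucinol. Ring A closes in a 6-exo-trig sense (enolate exo) at the ester carbonyl; closure on the C4 ring carbonyl would need a bridged ring with a bridgehead double bond and is excluded. The stereocentre at C8 of 9 forms racemic and is destroyed on aromatisation, so nothing needs control. The step needs the 8-aryloxy rather than the 6-aryloxy pattern, secured because the O1–C8a bond already exists in the pyranone and C8 is its only acidic carbon, and it needs C- rather than O-closure, secured by the dianion (terminal carbon most nucleophilic) and by the phenoxide product as thermodynamic sink. The product is the target itself, with no protecting group to remove.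

**Compound list**
1 | 3-(4-methoxyphenyl)prop-2-ynoic acid | COc1ccc(C#CC(=O)O)cc1 | starting material
2 | 3-(4-methoxyphenyl)prop-2-ynoyl chloride | COc1ccc(C#CC(=O)Cl)cc1 | intermediate
3 | genkwanin, 5-hydroxy-2-(4-hydroxyphenyl)-7-methoxy-4H-chromen-4-one | COc1cc(O)c2c(=O)cc(-c3ccc(O)cc3)oc2c1 | starting material
4 | ethyl 4-chloro-3-oxobutanoate | CCOC(=O)CC(=O)CCl | starting material
5 | ethyl 4-[4-(5-hydroxy-7-methoxy-4-oxo-4H-chromen-2-yl)phenoxy]-3-oxobutanoate | CCOC(=O)CC(=O)COc1ccc(-c2cc(=O)c3c(O)cc(OC)cc3o2)cc1 | intermediate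
6 | ethyl 2-{[4-(5-hydroxy-7-methoxy-4-oxo-4H-chromen-2-yl)phenoxy]acetyl}-5-(4-methoxyphenyl)-3-oxopent-4-ynoate | CCOC(=O)C(C(=O)COc1ccc(-c2cc(=O)c3c(O)cc(OC)cc3o2)cc1)C(=O)C#Cc1ccc(OC)cc1 | intermediate (not isolated)
7 | ethyl 2-{[4-(5-hydroxy-7-methoxy-4-oxo-4H-chromen-2-yl)phenoxy]methyl}-6-(4-methoxyphenyl)-4-oxo-4H-pyran-3-carboxylate | CCOC(=O)c1c(COc2ccc(-c3cc(=O)c4c(O)cc(OC)cc4o3)cc2)oc(-c2ccc(OC)cc2)cc1=O | intermediate (key-step precursor)
8 | 1-acetylimidazole | CC(=O)n1ccnc1 | starting material
9 | ethyl 2-{1-[4-(5-hydroxy-7-methoxy-4-oxo-4H-chromen-2-yl)phenoxy]-2-oxopropyl}-6-(4-methoxyphenyl)-4-oxo-4H-pyran-3-carboxylate (racemic) | CCOC(=O)c1c(C(Oc2ccc(-c3cc(=O)c4c(O)cc(OC)cc4o3)cc2)C(C)=O)oc(-c2ccc(OC)cc2)cc1=O | intermediate (not isolated)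
10 | 5,7-dihydroxy-8-[4-(5-hydroxy-7-methoxy-4-oxo-4H-chromen-2-yl)phenoxy]-2-(4-methoxyphenyl)-4H-chromen-4-one | COc1ccc(-c2cc(=O)c3c(O)cc(O)c(Oc4ccc(-c5cc(=O)c6c(O)cc(OC)cc6o5)cc4)c3o2)cc1 | target

Total step count: 4. Longest linear sequence: 3 steps (3 to 5 to 7 to 10, or 1 to 2 to 7 to 10).

**Steps most likely to fail**

Step 4. The acetyl group may go to oxygen (the dienolate oxygen or the 5-phenoxide of unit 2) instead of C8. The mono-enolate may close through oxygen on the ester to a fused 2-pyranone before the terminal carbanion forms. The amide bases may also open the pyranone ring. The fallback makes the two ring bonds in the opposite order, setting out from 7. The ethyl ester would be cleaved with Me3SnOH in 1,2-dichloroethane at 80 °C to 2-{[4-(5-hydroxy-7-methoxy-4-oxo-4H-chromen-2-yl)phenoxy]methyl}-6-(4-methoxyphenyl)-4-oxo-4H-pyran-3-carboxylic acid F1. 1,1'-Carbonyldiimidazole in THF would give the acyl imidazolide F2. Decarboxylative Claisen condensation of F2 with Mg(O2CCH2CO2Et)2 would give ethyl 3-[2-{[4-(5-hydroxy-7-methoxy-4-oxo-4H-chromen-2-yl)phenoxy]methyl}-6-(4-methoxyphenyl)-4-oxo-4H-pyran-3-yl]-3-oxopropanoate F3, which forms bond C5–C6 first. LiN(SiMe3)2 (3.2 equiv) in THF at −78 to 0 °C would then deprotonate the β-keto ester and C8 and close bond C7–C8 by Claisen condensation of the C8 carbanion on the new ester, the mode of acylphloroglucinol formation from poly-β-carbonyl esters, and the route is rejoined at 10.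

Step 3. Chloride, pyridine or the enolate carbon may add to the ynone in conjugate fashion instead of C-acylation, the 5-OH may be acylated, or 6 may close in the 5-exo mode to a furanone. The fallback replaces the ynone by an aroylketene and sets out from 5. 4-Methoxybenzoyl chloride, Meldrum's acid and pyridine would give 5-[hydroxy(4-methoxyphenyl)methylidene]-2,2-dimethyl-1,3-dioxane-4,6-dione F4. Heated with 5 in toluene at 100 °C, F4 would lose acetone and carbon dioxide to (4-methoxybenzoyl)ketene F5, which acylates the enol carbon of 5 to ethyl 2-{[4-(5-hydroxy-7-methoxy-4-oxo-4H-chromen-2-yl)phenoxy]acetyl}-5-(4-methoxyphenyl)-3,5-dioxopentanoate F6. CF3CO2H in CH2Cl2 would cyclodehydrate this 1,3,5-triketone, which can give only one 4-pyranone and under acid should not lactonise to a 2-pyranone, and the route is rejoined at 7.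

Step 2. Displacement on the enolate of the chloro keto ester may be slow, with self-condensation of 4 or partial alkylation at the 5-OH. The fallback builds the keto ester by homologation and sets out from 3. tert-Butyl bromoacetate and K2CO3 in acetone would give tert-butyl [4-(5-hydroxy-7-methoxy-4-oxo-4H-chromen-2-yl)phenoxy]acetate F7. CF3CO2H would give [4-(5-hydroxy-7-methoxy-4-oxo-4H-chromen-2-yl)phenoxy]acetic acid F8. 1,1'-Carbonyldiimidazole would give the imidazolide F9, and Mg(O2CCH2CO2Et)2 in THF would convert F9 by decarboxylative Claisen condensation into the keto ester, rejoining the route at 5.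

**Further compounds**
F1 | step 4 | 2-{[4-(5-hydroxy-7-methoxy-4-oxo-4H-chromen-2-yl)phenoxy]methyl}-6-(4-methoxyphenyl)-4-oxo-4H-pyran-3-carboxylic acid | O=C(O)c1c(COc2ccc(-c3cc(=O)c4c(O)cc(OC)cc4o3)cc2)oc(-c2ccc(OC)cc2)cc1=O
F2 | step 4 | 3-(1H-imidazol-1-ylcarbonyl)-2-{[4-(5-hydroxy-7-methoxy-4-oxo-4H-chromen-2-yl)phenoxy]methyl}-6-(4-methoxyphenyl)-4H-pyran-4-one | O=C(c1c(COc2ccc(-c3cc(=O)c4c(O)cc(OC)cc4o3)cc2)oc(-c2ccc(OC)cc2)cc1=O)n1ccnc1
F3 | step 4 | ethyl 3-[2-{[4-(5-hydroxy-7-methoxy-4-oxo-4H-chromen-2-yl)phenoxy]methyl}-6-(4-methoxyphenyl)-4-oxo-4H-pyran-3-yl]-3-oxopropanoate | CCOC(=O)CC(=O)c1c(COc2ccc(-c3cc(=O)c4c(O)cc(OC)cc4o3)cc2)oc(-c2ccc(OC)cc2)cc1=O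
F4 | step 3 | 5-[hydroxy(4-methoxyphenyl)methylidene]-2,2-dimethyl-1,3-dioxane-4,6-dione | COc1ccc(C(O)=C2C(=O)OC(C)(C)OC2=O)cc1
F5 | step 3 | (4-methoxybenzoyl)ketene, 3-(4-methoxyphenyl)-3-oxoprop-1-en-1-one | COc1ccc(C(=O)C=C=O)cc1
F6 | step 3 | ethyl 2-{[4-(5-hydroxy-7-methoxy-4-oxo-4H-chromen-2-yl)phenoxy]acetyl}-5-(4-methoxyphenyl)-3,5-dioxopentanoate | CCOC(=O)C(C(=O)COc1ccc(-c2cc(=O)c3c(O)cc(OC)cc3o2)cc1)C(=O)CC(=O)c1ccc(OC)cc1
F7 | step 2 | tert-butyl [4-(5-hydroxy-7-methoxy-4-oxo-4H-chromen-2-yl)phenoxy]acetate | CC(C)(C)OC(=O)COc1ccc(-c2cc(=O)c3c(O)cc(OC)cc3o2)cc1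
F8 | step 2 | [4-(5-hydroxy-7-methoxy-4-oxo-4H-chromen-2-yl)phenoxy]acetic acid | O=C(O)COc1ccc(-c2cc(=O)c3c(O)cc(OC)cc3o2)cc1
F9 | step 2 | 5-hydroxy-2-{4-[2-(1H-imidazol-1-yl)-2-oxoethoxy]phenyl}-7-methoxy-4H-chromen-4-one | O=C(COc1ccc(-c2cc(=O)c3c(O)cc(OC)cc3o2)cc1)n1ccnc1
A1 | direct plan | 2,4,6-trihydroxybenzaldehyde | O=Cc1c(O)cc(O)cc1O
A2 | direct plan | 4-fluorobenzaldehyde | O=Cc1ccc(F)cc1
A3 | direct plan | 4-[4,6-bis(benzyloxy)-2-hydroxy-3-iodophenoxy]benzaldehyde | O=Cc1ccc(Oc2c(O)c(I)c(OCc3ccccc3)cc2OCc2ccccc2)cc1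
A4 | direct plan | 4-ethynylanisole | COc1ccc(C#C)cc1
A5 | direct plan | 4-{[5,7-bis(benzyloxy)-2-(4-methoxyphenyl)-4-oxo-4H-chromen-8-yl]oxy}benzaldehyde | COc1ccc(-c2cc(=O)c3c(OCc4ccccc4)cc(OCc4ccccc4)c(Oc4ccc(C=O)cc4)c3o2)cc1
A6 | direct plan | 1-(2,6-dihydroxy-4-methoxyphenyl)ethanone | CC(=O)c1c(O)cc(OC)cc1O
A7 | direct plan | 5,7-bis(benzyloxy)-8-[4-(5-hydroxy-7-methoxy-4-oxo-4H-chromen-2-yl)phenoxy]-2-(4-methoxyphenyl)-4H-chromen-4-one | COc1ccc(-c2cc(=O)c3c(OCc4ccccc4)cc(OCc4ccccc4)c(Oc4ccc(-c5cc(=O)c6c(O)cc(OC)cc6o5)cc4)c3o2)cc1
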